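The dihydrofuran ring is disconnected at its C2–C3 bond. The furan ring holds a secondary benzylic oxygen at C3 next to C2, a carbon bonded to the ring oxygen O1 and to a 2-substituted propenyl unit. Read backwards, C3–O and the C2–C(=CH2) unit form a homoallylic alcohol, the product pattern of a [2,3]-Wittig rearrangement whose migrating allyl terminus is the O1-bound carbon. The precursor is thus an eight-membered 1,5-benzodioxocine: a cyclic benzyl allyl ether containing a Z enol ether (O1–C2=C3) and a silylated (R)-carbinol side chain. One ligand-controlled lithiation contracts it to the five-membered ring, setting C2–C3, both ring stereocentres and the isopropenyl group.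

Key step: step 7

Assumption: the sense of induction of the s-BuLi/bis(oxazoline) reagent on this new substrate is taken as (S,S)-ligand giving (2S,3S)-13; the (R,R)-ligand, equally available, would be used if the first run shows the opposite sense. (S,S)-t-Bu-box = 2,2'-(propane-2,2-diyl)bis[(4S)-4-tert-butyl-4,5-dihydro-1,3-oxazole].

Remark: the benzylic carbon is carried at the ester oxidation level (commercial 1), so that the phenol is the only hydroxyl group when the vinyl ether is made and no enolisable ketone is present when strong base is used.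

Step 1
Reactants: 1 methyl 5-acetyl-2-hydroxybenzoate; 2 ethenyl acetate (vinyl acetate)
Product: 3 methyl 5-acetyl-2-(ethenyloxy)benzoate
Conditions: [Ir(cod)Cl]2 (1 mol%), Na2CO3 (0.6 equiv), toluene, 100 °C
Reagents that add atoms: none
Why: Iridium-catalysed transfer vinylation (addition of the phenoxide to iridium-bound vinyl acetate, then loss of acetate) etherifies the only hydroxyl group, an acidic phenol, under conditions that leave the methyl ketone and the ester untouched.

Step 2
Reactants: 3 methyl 5-acetyl-2-(ethenyloxy)benzoate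
Product: 4 methyl 2-(ethenyloxy)-5-[(1R)-1-hydroxyethyl]benzoate
Conditions: RuCl[(R,R)-TsDPEN](p-cymene) (1 mol%), HCO2Na, H2O/MeOH (1:1), 40 °C
Reagents that add atoms: none
Why: Noyori-type asymmetric transfer hydrogenation: the (R,R)-TsDPEN ruthenium hydride delivers hydride to the Si face of the aryl methyl ketone through the six-membered N–H···O=C transition state, which sets the (R)-carbinol, while neutral aqueous formate makes the reduction irreversible and spares the ester and the aryl vinyl ether.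

Step 3
Reactants: 4 methyl 2-(ethenyloxy)-5-[(1R)-1-hydroxyethyl]benzoate
Product: 5 methyl 2-(ethenyloxy)-5-[(1R)-1-{[tri(propan-2-yl)silyl]oxy}ethyl]benzoate
Conditions: TIPSCl, imidazole, DMAP (cat.), DMF, 40 °C
Reagents that add atoms: chlorotri(propan-2-yl)silane, CC(C)[Si](Cl)(C(C)C)C(C)C
Why: Imidazole-mediated silylation of the only free hydroxyl group; the bulky TIPS ether is chosen because it survives i-Bu2AlH, NaH and s-BuLi and later screens the side-chain methine from lithiation.

Step 4
Reactants: 5 methyl 2-(ethenyloxy)-5-[(1R)-1-{[tri(propan-2-yl)silyl]oxy}ethyl]benzoate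
Product: 6 {2-(ethenyloxy)-5-[(1R)-1-{[tri(propan-2-yl)silyl]oxy}ethyl]phenyl}methanol
Conditions: i-Bu2AlH, CH2Cl2, −78 to 0 °C; aq. potassium sodium tartrate
Reagents that add atoms: none
Why: Hydride reduction of the aryl ester to the primary benzylic alcohol, to which the silyl ether and the vinyl ether are inert; 6 is kept free of acid because its hydroxyl group could add to the neighbouring vinyl ether.

Step 5
Reactants: 6 {2-(ethenyloxy)-5-[(1R)-1-{[tri(propan-2-yl)silyl]oxy}ethyl]phenyl}methanol; 7 3-chloro-2-methylprop-1-ene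
Product: 9 1-(ethenyloxy)-2-{[(2-methylprop-2-en-1-yl)oxy]methyl}-4-[(1R)-1-{[tri(propan-2-yl)silyl]oxy}ethyl]benzene, via sodium benzyl alkoxide 8 (not isolated)
Conditions: NaH, THF/DMF, 0 °C; then 7, rt
Reagents that add atoms: none
Why: Williamson ether synthesis: the primary alkoxide 8 displaces chloride from the allylic halide, and no other acidic or electrophilic site is present.

Step 6
Reactants: 9 1-(ethenyloxy)-2-{[(2-methylprop-2-en-1-yl)oxy]methyl}-4-[(1R)-1-{[tri(propan-2-yl)silyl]oxy}ethyl]benzene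
Product: 10 (Z)-3-methyl-8-[(1R)-1-{[tri(propan-2-yl)silyl]oxy}ethyl]-4H,6H-1,5-benzodioxocine
Conditions: second-generation Grubbs catalyst (10 mol%), toluene (0.005 M), 80 °C, argon sparge
Reagents that add atoms: none
Why: Ring-closing metathesis of an enol ether: the ruthenium carbene formed at the aryl vinyl ether (an aryloxycarbene, less stabilised than an alkoxycarbene) adds to the tethered 1,1-disubstituted alkene at 80 °C, loss of ethene drives the closure, the ortho-disubstituted arene holds the two alkenes close, and the ring allows only the Z enol ether.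

Step 7
Reactants: 10 (Z)-3-methyl-8-[(1R)-1-{[tri(propan-2-yl)silyl]oxy}ethyl]-4H,6H-1,5-benzodioxocine
Product: 13 (2S,3S)-2-(prop-1-en-2-yl)-5-[(1R)-1-{[tri(propan-2-yl)silyl]oxy}ethyl]-2,3-dihydro-1-benzofuran-3-ol, via C6-lithiated benzodioxocine 11 (not isolated), via lithium benzofuran-3-olate 12 (not isolated)
Conditions: s-BuLi (1.3 equiv), (S,S)-t-Bu-box (1.5 equiv), hexane, −78 °C; then H2O
Reagents that add atoms: none
Why: Proposed new method: the ligand-bound s-BuLi removes a benzylic hydrogen at C6 of 10 (benzodioxocine numbering, α to O5) to give 11, whose carbanion bonds to enol ether carbon C2 while the allylic C4–O5 bond breaks and the double bond shifts to C3=C4, a concerted [2,3]-Wittig shift that delivers alkoxide 12 and, on quenching, 13. The closest known reaction types are the [2,3]-Wittig ring contraction of macrocyclic allylic ethers with chiral lithium amides and the bis(oxazoline)-controlled enantioselective [2,3]-Wittig rearrangement of acyclic benzyl allyl ethers; new here are the medium ring and the oxygen-bearing allyl terminus. The dihydrofuran ring (O1, C2, former C6, C6a, C10a) closes transannularly in a 5-exo-trig, SN2′-type mode, the attacked C2=C3 bond lying outside the new ring. Since the new ring and the five-centre array C6–O5–C4–C3–C2 share the forming bond and can only be cis-fused, O5 and C3 end up on the same face, which fixes the C3 oxygen and the isopropenyl group of 13 as cis. The absolute configuration (2S,3S) is set by the chiral ligand on lithium, through removal of the pro-S hydrogen at C6 (retentive lithiation, C–C bond formation with inversion) or, if 11 epimerises, through the faster-rearranging ligated diastereomer. The step needs lithiation at C6 in preference to allylic C4, vinylic C2–H and the side-chain methine: a C4 anion would place charge on oxygen-substituted C2, C2–H lithiation is slow in hexane at −78 °C, and the methine is screened by its methyl group and the TIPS ether, which also keeps 10 soluble in hexane.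

Step 8
Reactants: 13 (2S,3S)-2-(prop-1-en-2-yl)-5-[(1R)-1-{[tri(propan-2-yl)silyl]oxy}ethyl]-2,3-dihydro-1-benzofuran-3-ol
Product: 15 (2S,3R)-2-(prop-1-en-2-yl)-5-[(1R)-1-{[tri(propan-2-yl)silyl]oxy}ethyl]-2,3-dihydro-1-benzofuran-3-yl acetate, via alkoxytriphenylphosphonium acetate 14 (not isolated)
Conditions: PPh3, DIAD, AcOH, toluene, 0 °C to rt
Reagents that add atoms: acetic acid, CC(=O)O
Why: Mitsunobu reaction: acetate displaces the oxyphosphonium group of 14 at C3 by SN2 with inversion, entering from the face opposite to the isopropenyl group, so the (3R) trans acetate results (a competing ionised pathway would be captured from the same open face) while C2 and the side-chain centre are not involved.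

Step 9
Reactants: 15 (2S,3R)-2-(prop-1-en-2-yl)-5-[(1R)-1-{[tri(propan-2-yl)silyl]oxy}ethyl]-2,3-dihydro-1-benzofuran-3-yl acetate
Product: 16 (2S,3R)-5-[(1R)-1-hydroxyethyl]-2-(prop-1-en-2-yl)-2,3-dihydro-1-benzofuran-3-yl acetate
Conditions: Bu4NF, AcOH (1:1), THF, rt
Reagents that add atoms: none
Why: Fluoride-induced desilylation driven by the Si–F bond; buffering with acetic acid keeps the medium non-basic so that the C3 acetate is neither cleaved nor eliminated.

Step 10
Reactants: 16 (2S,3R)-5-[(1R)-1-hydroxyethyl]-2-(prop-1-en-2-yl)-2,3-dihydro-1-benzofuran-3-yl acetate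
Product: 17 (1R)-1-[(2S,3R)-3-(acetyloxy)-2-(prop-1-en-2-yl)-2,3-dihydro-1-benzofuran-5-yl]ethyl (2E)-2-methylbut-2-enoate
Conditions: tigloyl chloride, pyridine, DMAP (cat.), CH2Cl2, 0 °C to rt
Reagents that add atoms: (2E)-2-methylbut-2-enoyl chloride (tigloyl chloride), C/C=C(\C)C(=O)Cl
Why: DMAP-catalysed acylation of the secondary alcohol by the acid chloride takes place at oxygen, so the (R) centre is retained, and the (E)-tiglate, the stable geometry, is carried over unchanged from the reagent.

Step 11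
Reactants: 17 (1R)-1-[(2S,3R)-3-(acetyloxy)-2-(prop-1-en-2-yl)-2,3-dihydro-1-benzofuran-5-yl]ethyl (2E)-2-methylbut-2-enoate
Product: 19 (1R)-1-[(2S,3R)-3-(acetyloxy)-2-(3-oxoprop-1-en-2-yl)-2,3-dihydro-1-benzofuran-5-yl]ethyl (2E)-2-methylbut-2-enoate, via primary allylic alcohol 18 (not isolated)
Conditions: SeO2, 1,4-dioxane, 70 °C
Reagents that add atoms: selenium dioxide, O=[Se]=O
Why: Riley allylic oxidation: ene reaction of SeO2 at the electron-rich 1,1-disubstituted alkene and [2,3]-shift give allylic alcohol 18, which is oxidised further to the enal under the same conditions; the methyl group reacts in preference to the C2 methine, and the electron-poor tiglate alkene does not enter the ene step.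

Compound list
1 | methyl 5-acetyl-2-hydroxybenzoate | COC(=O)c1cc(C(C)=O)ccc1O | starting material
2 | ethenyl acetate (vinyl acetate) | C=COC(C)=O | starting material
3 | methyl 5-acetyl-2-(ethenyloxy)benzoate | COC(=O)c1cc(C(C)=O)ccc1OC=C | intermediate
4 | methyl 2-(ethenyloxy)-5-[(1R)-1-hydroxyethyl]benzoate | COC(=O)c1cc([C@@H](C)O)ccc1OC=C | intermediate
5 | methyl 2-(ethenyloxy)-5-[(1R)-1-{[tri(propan-2-yl)silyl]oxy}ethyl]benzoate | COC(=O)c1cc([C@@H](C)O[Si](C(C)C)(C(C)C)C(C)C)ccc1OC=C | intermediate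
6 | {2-(ethenyloxy)-5-[(1R)-1-{[tri(propan-2-yl)silyl]oxy}ethyl]phenyl}methanol | OCc1cc([C@@H](C)O[Si](C(C)C)(C(C)C)C(C)C)ccc1OC=C | intermediate
7 | 3-chloro-2-methylprop-1-ene | C=C(C)CCl | starting material
8 | sodium {2-(ethenyloxy)-5-[(1R)-1-{[tri(propan-2-yl)silyl]oxy}ethyl]phenyl}methanolate | [Na+].[O-]Cc1cc([C@@H](C)O[Si](C(C)C)(C(C)C)C(C)C)ccc1OC=C | intermediate (not isolated)
9 | 1-(ethenyloxy)-2-{[(2-methylprop-2-en-1-yl)oxy]methyl}-4-[(1R)-1-{[tri(propan-2-yl)silyl]oxy}ethyl]benzene | C=C(C)COCc1cc([C@@H](C)O[Si](C(C)C)(C(C)C)C(C)C)ccc1OC=C | intermediate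
10 | (Z)-3-methyl-8-[(1R)-1-{[tri(propan-2-yl)silyl]oxy}ethyl]-4H,6H-1,5-benzodioxocine | C/C1=C/Oc2ccc([C@@H](C)O[Si](C(C)C)(C(C)C)C(C)C)cc2COC1 | intermediate (precursor of the key step)
11 | [(6S)-3-methyl-8-[(1R)-1-{[tri(propan-2-yl)silyl]oxy}ethyl]-4H,6H-1,5-benzodioxocin-6-yl]lithium (ligand-bound; configuration as expected under ligand control) | C/C1=C/Oc2ccc([C@@H](C)O[Si](C(C)C)(C(C)C)C(C)C)cc2[C@H]([Li])OC1 | intermediate (not isolated)
12 | lithium (2S,3S)-2-(prop-1-en-2-yl)-5-[(1R)-1-{[tri(propan-2-yl)silyl]oxy}ethyl]-2,3-dihydro-1-benzofuran-3-olate | C=C(C)[C@@H]1Oc2ccc([C@@H](C)O[Si](C(C)C)(C(C)C)C(C)C)cc2[C@@H]1[O-].[Li+] | intermediate (not isolated)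
13 | (2S,3S)-2-(prop-1-en-2-yl)-5-[(1R)-1-{[tri(propan-2-yl)silyl]oxy}ethyl]-2,3-dihydro-1-benzofuran-3-ol | C=C(C)[C@@H]1Oc2ccc([C@@H](C)O[Si](C(C)C)(C(C)C)C(C)C)cc2[C@@H]1O | intermediate (product of the key step)
14 | {[(2S,3S)-2-(prop-1-en-2-yl)-5-[(1R)-1-{[tri(propan-2-yl)silyl]oxy}ethyl]-2,3-dihydro-1-benzofuran-3-yl]oxy}(triphenyl)phosphonium acetate | C=C(C)[C@@H]1Oc2ccc([C@@H](C)O[Si](C(C)C)(C(C)C)C(C)C)cc2[C@@H]1O[P+](c1ccccc1)(c1ccccc1)c1ccccc1.CC(=O)[O-] | intermediate (not isolated)
15 | (2S,3R)-2-(prop-1-en-2-yl)-5-[(1R)-1-{[tri(propan-2-yl)silyl]oxy}ethyl]-2,3-dihydro-1-benzofuran-3-yl acetate | C=C(C)[C@@H]1Oc2ccc([C@@H](C)O[Si](C(C)C)(C(C)C)C(C)C)cc2[C@H]1OC(C)=O | intermediate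
16 | (2S,3R)-5-[(1R)-1-hydroxyethyl]-2-(prop-1-en-2-yl)-2,3-dihydro-1-benzofuran-3-yl acetate | C=C(C)[C@@H]1Oc2ccc([C@@H](C)O)cc2[C@H]1OC(C)=O | intermediate
17 | (1R)-1-[(2S,3R)-3-(acetyloxy)-2-(prop-1-en-2-yl)-2,3-dihydro-1-benzofuran-5-yl]ethyl (2E)-2-methylbut-2-enoate | C=C(C)[C@@H]1Oc2ccc([C@@H](C)OC(=O)/C(C)=C/C)cc2[C@H]1OC(C)=O | intermediate
18 | (1R)-1-[(2S,3R)-3-(acetyloxy)-2-(3-hydroxyprop-1-en-2-yl)-2,3-dihydro-1-benzofuran-5-yl]ethyl (2E)-2-methylbut-2-enoate | C=C(CO)[C@@H]1Oc2ccc([C@@H](C)OC(=O)/C(C)=C/C)cc2[C@H]1OC(C)=O | intermediate (not isolated)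
19 | (1R)-1-[(2S,3R)-3-(acetyloxy)-2-(3-oxoprop-1-en-2-yl)-2,3-dihydro-1-benzofuran-5-yl]ethyl (2E)-2-methylbut-2-enoate | C=C(C=O)[C@@H]1Oc2ccc([C@@H](C)OC(=O)/C(C)=C/C)cc2[C@H]1OC(C)=O | target

Total step count: 11
Longest linear sequence: 11 steps (1 to 19)

Steps most likely to fail

1. Step 7 (the proposed new method). Three things may go wrong.
- Lithiation may occur at another site (allylic C4 or vinylic C2–H).
- The benzylic carbanion may rearrange by the radical [1,2]-pathway to a seven-membered ring.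
- Reagent control over the two new centres relative to the remote (R)-carbinol may be poor.

Fallback with known chemistry, setting out from 6 and rejoining the route at 15, so that neither the ring contraction nor the inversion is needed. Oxidation of 6 with MnO2 in CH2Cl2 should give 2-(ethenyloxy)-5-[(1R)-1-{[tri(propan-2-yl)silyl]oxy}ethyl]benzaldehyde F1. Brief hydrolysis of the aryl vinyl ether (dilute HCl, aqueous THF) should free 2-hydroxy-5-[(1R)-1-{[tri(propan-2-yl)silyl]oxy}ethyl]benzaldehyde F2, which is silylated (TBSCl, imidazole, DMF) to 2-{[tert-butyl(dimethyl)silyl]oxy}-5-[(1R)-1-{[tri(propan-2-yl)silyl]oxy}ethyl]benzaldehyde F3. Asymmetric sulfonium-ylide epoxidation (Corey–Chaykovsky type) follows, with the (2-methylprop-2-en-1-yl)sulfonium salt of isothiocineole and LiN(SiMe3)2 in THF at −78 °C. The sulfide enantiomer is chosen for the (2R,3R) series. This should give the trans vinyl epoxide tert-butyl(dimethyl){2-[(2R,3R)-3-(prop-1-en-2-yl)oxiran-2-yl]-4-[(1R)-1-{[tri(propan-2-yl)silyl]oxy}ethyl]phenoxy}silane F4. K2CO3 in MeOH removes the aryl silyl ether, and the phenoxide opens the epoxide at its allylic carbon with inversion. The product should be the trans alcohol (2S,3R)-2-(prop-1-en-2-yl)-5-[(1R)-1-{[tri(propan-2-yl)silyl]oxy}ethyl]-2,3-dihydro-1-benzofuran-3-ol F5. Ac2O, pyridine and DMAP convert F5 into 15.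

2. Step 6. The catalyst may be held as the heteroatom-stabilised aryloxycarbene, which turns over too slowly with the 1,1-disubstituted alkene. Bimolecular metathesis of the vinyl ether or hydride-induced alkene migration would then win over ring closure.

Fallback, setting out from 6 and rejoining at 10: a relay tether moves catalyst loading to a terminal allyl ether. Prenyl bromide and allyl alcohol (NaH, THF) give 3-methyl-1-(prop-2-en-1-yloxy)but-2-ene F6. SeO2 (cat.)/t-BuOOH oxidises its (E)-methyl group to (2E)-2-methyl-4-(prop-2-en-1-yloxy)but-2-en-1-ol F7. MsCl/Et3N gives (2E)-2-methyl-4-(prop-2-en-1-yloxy)but-2-en-1-yl methanesulfonate F8. Alkylation of alkoxide 8 (from 6 and NaH) with F8 gives the relay ether 1-(ethenyloxy)-2-({[(2E)-2-methyl-4-(prop-2-en-1-yloxy)but-2-en-1-yl]oxy}methyl)-4-[(1R)-1-{[tri(propan-2-yl)silyl]oxy}ethyl]benzene F9. With the second-generation Grubbs catalyst, the ruthenium should load at the allyl terminus of F9 and expel 2,5-dihydrofuran. That leaves the disubstituted alkylidene at the future C3, which then closes on the aryl vinyl ether to give 10.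

3. Step 8. The activated C3 oxygen of 14 lies anti to the C2 hydrogen, so base-induced elimination to the aromatic benzofuran may outrun substitution. The comparatively basic acetate and the slow reaction of a weakly acidic pronucleophile favour this.

Fallback, setting out from 13 and rejoining at 15: the inversion is separated from the acetylation. A Mitsunobu reaction with 4-nitrobenzoic acid (PPh3, DIAD, toluene, 0 °C), a more acidic pronucleophile whose carboxylate is a weaker base, should give (2S,3R)-2-(prop-1-en-2-yl)-5-[(1R)-1-{[tri(propan-2-yl)silyl]oxy}ethyl]-2,3-dihydro-1-benzofuran-3-yl 4-nitrobenzoate F10. Methanolysis (K2CO3, MeOH) gives the trans alcohol (2S,3R)-2-(prop-1-en-2-yl)-5-[(1R)-1-{[tri(propan-2-yl)silyl]oxy}ethyl]-2,3-dihydro-1-benzofuran-3-ol F5. Ac2O, pyridine and DMAP then give 15.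

Further compounds
F1 | step 7 | 2-(ethenyloxy)-5-[(1R)-1-{[tri(propan-2-yl)silyl]oxy}ethyl]benzaldehyde | O=Cc1cc([C@@H](C)O[Si](C(C)C)(C(C)C)C(C)C)ccc1OC=C
F2 | step 7 | 2-hydroxy-5-[(1R)-1-{[tri(propan-2-yl)silyl]oxy}ethyl]benzaldehyde | O=Cc1cc([C@@H](C)O[Si](C(C)C)(C(C)C)C(C)C)ccc1O
F3 | step 7 | 2-{[tert-butyl(dimethyl)silyl]oxy}-5-[(1R)-1-{[tri(propan-2-yl)silyl]oxy}ethyl]benzaldehyde | O=Cc1cc([C@@H](C)O[Si](C(C)C)(C(C)C)C(C)C)ccc1O[Si](C)(C)C(C)(C)C
F4 | step 7 | tert-butyl(dimethyl){2-[(2R,3R)-3-(prop-1-en-2-yl)oxiran-2-yl]-4-[(1R)-1-{[tri(propan-2-yl)silyl]oxy}ethyl]phenoxy}silane | C=C(C)[C@H]1O[C@@H]1c1cc([C@@H](C)O[Si](C(C)C)(C(C)C)C(C)C)ccc1O[Si](C)(C)C(C)(C)C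
F5 | step 7 | (2S,3R)-2-(prop-1-en-2-yl)-5-[(1R)-1-{[tri(propan-2-yl)silyl]oxy}ethyl]-2,3-dihydro-1-benzofuran-3-ol | C=C(C)[C@@H]1Oc2ccc([C@@H](C)O[Si](C(C)C)(C(C)C)C(C)C)cc2[C@H]1O
F6 | step 6 | 3-methyl-1-(prop-2-en-1-yloxy)but-2-ene | CC(C)=CCOCC=C
F7 | step 6 | (2E)-2-methyl-4-(prop-2-en-1-yloxy)but-2-en-1-ol | C=CCOC/C=C(\C)CO
F8 | step 6 | (2E)-2-methyl-4-(prop-2-en-1-yloxy)but-2-en-1-yl methanesulfonate | C=CCOC/C=C(\C)COS(C)(=O)=O
F9 | step 6 | 1-(ethenyloxy)-2-({[(2E)-2-methyl-4-(prop-2-en-1-yloxy)but-2-en-1-yl]oxy}methyl)-4-[(1R)-1-{[tri(propan-2-yl)silyl]oxy}ethyl]benzene | C=COc1ccc([C@@H](C)O[Si](C(C)C)(C(C)C)C(C)C)cc1COC/C(C)=C/COCC=C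
F10 | step 8 | (2S,3R)-2-(prop-1-en-2-yl)-5-[(1R)-1-{[tri(propan-2-yl)silyl]oxy}ethyl]-2,3-dihydro-1-benzofuran-3-yl 4-nitrobenzoate | C=C(C)[C@@H]1Oc2ccc([C@@H](C)O[Si](C(C)C)(C(C)C)C(C)C)cc2[C@H]1OC(=O)c1ccc([N+](=O)[O-])cc1
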